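The easy step is a division: I take each substrate to reach double product with two partners, so I count partner per substrate charged.

| setting | ash | alder | cedar | flask |
|---|---|---|---|---|
| substrate | 0.097 M | 0.097 M | 0.19 M | 0.097 M |
| partner | 0.16 M | 0.36 M | 0.242 M | 0.242 M |
| scavenger | 0.146 M | 0.146 M | 0.146 M | 0.146 M |
| remark | run made earlier | run made earlier | run made earlier |  |
| time |  |  |  | 5.0 min |

| run | time / min | substrate / % | single product / % |
|---|---|---|---|
| ash | 0.500 | 55.4 | 25.9 |
| ash | 1.00 | 38.7 | 27.5 |
| ash | 1.50 | 30.5 | 25.2 |
| ash | 2.50 | 21.7 | 22.0 |
| ash | 3.00 | 19.9 | 19.8 |
| ash | 4.00 | 16.8 | 18.2 |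
| alder | 0.500 | 28.0 | 24.2 |
| alder | 1.00 | 12.4 | 13.2 |
| alder | 1.50 | 5.7 | 7.5 |
| alder | 2.50 | 1.9 | 2.3 |
| alder | 3.00 | 0.9 | 1.7 |
| alder | 4.00 | 0.1 | 0.3 |
| cedar | 0.333 | 52.0 | 24.4 |
| cedar | 1.00 | 30.4 | 25.0 |
| cedar | 2.00 | 20.2 | 21.1 |
| cedar | 3.00 | 17.1 | 18.8 |
| cedar | 4.00 | 16.2 | 18.7 |

(each reading ± 0.3 percentage points)

- the analysis behind the earlier runs scatters by 0.3 percentage points, standard deviation
- a reading or a percentage of single product counts all its forms, free or not
- a reading of substrate is of its free form alone

* amount of substrate at 5.0 min, in percent of the substrate charged
* amount of single product at 5.0 min, in percent of the substrate charged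
* amount of double product at 5.0 min, in percent of the substrate charged

In the flask that count, less two, is 0.495, and I carry this surplus, the partner charge as a fraction of the substrate charge less the two that full conversion takes. With double product as the remainder, partner left is the surplus plus twice the substrate plus the single product, all as fractions of the substrate charge. But the cedar run, charged with more substrate, would then have drawn 1.49 from a partner charge of 1.27, so the remainder in that run is not all double product, and I calibrate on alder, which has the flask's substrate and scavenger charges.

Late in the ash run single product reads 18.2% against 16.8% of substrate, so I write partner left as the surplus plus three substrates and freeze that surplus. For a step first order in substrate and first order in partner, the logarithm of partner left over substrate then climbs steadily, at a pace proportional to the surplus. The alder run, with surplus 1.71, reads a climb of 1.19 /min, so this flask climbs 0.345 /min. By 5.0 min I reckon substrate at 2.98%, single product about the same, and double product at 94.0%.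

The forecast says 2.6%, 3.5% and 93%, holding that the flask “ends between ash and alder”.

The flask gives 2.48%, 3.29% and 93.1%.

    scavenger + released group → scavenged by-product (k = 2.10 /M/s)
    substrate + released group ⇌ idle adduct, settled at all times (K = 12.0 /M)
    crystals ⇌ single product, rate k3*(cs3 - [single product]) while solid is left; crystals form when [single product] > cs3 (solubility = 0.0620 M, k = 1.80 /s)
    partner + single product → double product + released group (k = 0.220 /M/s)
    substrate + partner → single product + released group (k = 0.140 /M/s)

In the flask the half-life of substrate by its step with partner is 0.54 min at 0.609 min, short against 5.0 min. At 5.0 min the flask makes dissolved single product at 0.480 of the rate at which it uses it up. The surplus is 19.8% of the partner charge, and at 50.0 min the flask holds 19.8% of it. A neighbour flask charged with 0.060 M of partner has a surplus of −1.38: partner is its limiting reagent, down to 1.62% of its charge at 5.00 min, with substrate at 55.8%.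

The runs were generated by integration with made-up constants; the scatter is artificial.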